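**Retrosynthetic overview**
1. The target (21) ⇐ one-pot syn-hydrogenation and hydrogenolysis of the pentabenzyl 3-aroyl-1H-indene 20; H2 adds anti to the existing aryl-bearing stereocentre and sets the other two centres all-cis.
2. 20 ⇐ carbonylative Stille coupling of enol triflate 19 with arylstannane 7; 19 ⇐ trans-2,3-diarylindanone 17.
3. 17 ⇐ one-pot asymmetric CuH 1,4-reduction / Pd α-arylation of 3-arylindenone 15 (sets the 3,5-dioxyphenyl-bearing centre).
4. 15 ⇐ intramolecular aldol condensation of 2-acetylbenzophenone 13. This is the only ring-forming step: the five-membered ring is closed onto bought benzene rings.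
5. 13 ⇐ aryllithium from bromo ketal 10 (from acetophenone 8) + Weinreb amide 3 (from methyl 3,5-dihydroxybenzoate 1).

Assumption: the SMILES is taken literally, i.e. (1R,2R,3R) with the aroyl, 4-hydroxyphenyl and 3,5-dihydroxyphenyl groups all cis on the five-membered ring.

**Step 1**
Reactants: 1 methyl 3,5-dihydroxybenzoate
Product: 2 methyl 3,5-bis(benzyloxy)benzoate
Conditions: BnBr (2.2 equiv), K2CO3, acetone, reflux
Reagents that add atoms: benzyl bromide, BrCc1ccccc1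
Why: Williamson ether synthesis (SN2 O-benzylation of both phenoxides); no stereocentre.

**Step 2**
Reactants: 2 methyl 3,5-bis(benzyloxy)benzoate
Product: 3 3,5-bis(benzyloxy)-N-methoxy-N-methylbenzamide
Conditions: MeNHOMe·HCl (1.5 equiv), i-PrMgCl (3 equiv), THF, −20 → 0 °C
Reagents that add atoms: N,O-dimethylhydroxylamine hydrochloride, Cl.CNOC
Why: direct ester-to-Weinreb-amide aminolysis by the magnesium amide formed in situ.

**Step 3**
Reactants: 4 4-bromophenol
Product: 5 1-(benzyloxy)-4-bromobenzene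
Conditions: BnBr, K2CO3, acetone, reflux
Reagents that add atoms: benzyl bromide, BrCc1ccccc1
Why: Williamson ether synthesis; 5 serves both as the α-arylation partner and as the stannane precursor.

**Step 4**
Reactants: 5 1-(benzyloxy)-4-bromobenzene
Product: 7 [4-(benzyloxy)phenyl]tributylstannane, via aryllithium 6 (not isolated)
Conditions: n-BuLi, THF, −78 °C; then Bu3SnCl, −78 °C → rt
Reagents that add atoms: tributyltin chloride, CCCC[Sn](Cl)(CCCC)CCCC
Why: bromine–lithium exchange followed by stannylation of the aryllithium.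

**Step 5**
Reactants: 8 1-[3,5-bis(benzyloxy)phenyl]ethan-1-one
Product: 9 1-[3,5-bis(benzyloxy)-2-bromophenyl]ethan-1-one
Conditions: NBS (1.05 equiv), MeCN, 0 °C → rt
Reagents that add atoms: N-bromosuccinimide, O=C1CCC(=O)N1Br
Why: electrophilic aromatic bromination at C-2 (ortho to one and para to the other benzyloxy group), the site known for the dimethoxy analogue.

**Step 6**
Reactants: 9 1-[3,5-bis(benzyloxy)-2-bromophenyl]ethan-1-one
Product: 10 2-[3,5-bis(benzyloxy)-2-bromophenyl]-2-methyl-1,3-dioxolane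
Conditions: HOCH2CH2OH, p-TsOH (cat.), toluene, reflux, Dean–Stark
Reagents that add atoms: ethylene glycol, OCCO
Why: acid-catalysed ketalisation masks the enolisable ketone before metalation.

**Step 7**
Reactants: 10 2-[3,5-bis(benzyloxy)-2-bromophenyl]-2-methyl-1,3-dioxolane; 3 3,5-bis(benzyloxy)-N-methoxy-N-methylbenzamide
Product: 13 1-{3,5-bis(benzyloxy)-2-[3,5-bis(benzyloxy)benzoyl]phenyl}ethan-1-one, via aryllithium 11 (not isolated), via ketal ketone 12 (not isolated)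
Conditions: n-BuLi, THF, −78 °C; 3, −78 → 0 °C; then 2 M HCl, THF, rt
Reagents that add atoms: water, O
Why: Br/Li exchange and Weinreb ketone synthesis (the N,O-chelate stops over-addition), then the acidic work-up hydrolyses the dioxolane to the 1,2-diacylbenzene.

**Step 8 (key ring closure)**
Reactants: 13 1-{3,5-bis(benzyloxy)-2-[3,5-bis(benzyloxy)benzoyl]phenyl}ethan-1-one
Product: 15 4,6-bis(benzyloxy)-3-[3,5-bis(benzyloxy)phenyl]-1H-inden-1-one, via aldol adduct 14 (not isolated)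
Conditions: KOH, EtOH–THF, rt; then p-TsOH (cat.), toluene, 60 °C
Reagents that add atoms: none
Why: intramolecular aldol condensation, in which the methyl-ketone enolate (the only enolisable site) adds 5-exo-trig to the non-enolisable diaryl ketone and the tertiary benzylic carbinol dehydrates to the achiral indenone.

**Step 9**
Reactants: 15 4,6-bis(benzyloxy)-3-[3,5-bis(benzyloxy)phenyl]-1H-inden-1-one; 5 1-(benzyloxy)-4-bromobenzene
Product: 17 (2R,3R)-4,6-bis(benzyloxy)-2-[4-(benzyloxy)phenyl]-3-[3,5-bis(benzyloxy)phenyl]-2,3-dihydro-1H-inden-1-one (2,3-trans), via bis(enoxy)silane 16 (not isolated)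
Conditions: CuCl/NaOt-Bu/p-Tol-BINAP (5 mol %; ligand enantiomer chosen for 3R in 17), Ph2SiH2 (0.55 equiv), toluene, 0 °C; then 5, Pd(OAc)2/P(t-Bu)3 (cat.), CsF, THF, rt → 50 °C
Reagents that add atoms: none
Why: Buchwald-type asymmetric CuH conjugate reduction delivers hydride to the Si face of C-3 to give the (R) centre, and the silyl enol ether is then arylated at C-2 by Pd/fluoride anti to the C-3 aryl; the ligand hand is the one that gives the configuration drawn, which must be confirmed on 17.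

**Step 10**
Reactants: 17 (2R,3R)-4,6-bis(benzyloxy)-2-[4-(benzyloxy)phenyl]-3-[3,5-bis(benzyloxy)phenyl]-2,3-dihydro-1H-inden-1-one
Product: 19 (1R)-5,7-bis(benzyloxy)-2-[4-(benzyloxy)phenyl]-1-[3,5-bis(benzyloxy)phenyl]-1H-inden-3-yl trifluoromethanesulfonate, via potassium enolate 18 (not isolated)
Conditions: KHMDS (1.0 equiv), THF, −78 °C; cannulated into Comins' reagent, THF, −78 °C
Reagents that add atoms: Comins' reagent, N-(5-chloropyridin-2-yl)-N-(trifluoromethylsulfonyl)trifluoromethanesulfonamide, Clc1ccc(nc1)N(S(=O)(=O)C(F)(F)F)S(=O)(=O)C(F)(F)F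
Why: O-triflation of the only possible enolate removes the C-2 centre and keeps the aryl-bearing sp3 carbon untouched (β to the ketone); no excess base and inverse addition keep the now acidic indene C–H from being deprotonated.

**Step 11**
Reactants: 19 (1R)-5,7-bis(benzyloxy)-2-[4-(benzyloxy)phenyl]-1-[3,5-bis(benzyloxy)phenyl]-1H-inden-3-yl trifluoromethanesulfonate; 7 [4-(benzyloxy)phenyl]tributylstannane
Product: 20 {(1S)-5,7-bis(benzyloxy)-2-[4-(benzyloxy)phenyl]-1-[3,5-bis(benzyloxy)phenyl]-1H-inden-3-yl}[4-(benzyloxy)phenyl]methanone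
Conditions: Pd(PPh3)4 (5 mol %), LiCl (3 equiv), CO (1 atm), THF, 60 °C
Reagents that add atoms: carbon monoxide, [C-]#[O+]
Why: carbonylative Stille coupling (oxidative addition, CO insertion, aryl transfer from tin) builds the aroyl group under base-free conditions, so the γ-C–H of the enone is not epimerised; the descriptor changes from R to S only through CIP priorities.

**Step 12**
Reactants: 20 {(1S)-5,7-bis(benzyloxy)-2-[4-(benzyloxy)phenyl]-1-[3,5-bis(benzyloxy)phenyl]-1H-inden-3-yl}[4-(benzyloxy)phenyl]methanone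
Product: 21 [(1R,2R,3R)-3-(3,5-dihydroxyphenyl)-4,6-dihydroxy-2-(4-hydroxyphenyl)-2,3-dihydro-1H-inden-1-yl](4-hydroxyphenyl)methanone (all-cis)
Conditions: H2 (1 atm), 10% Pd/C, EtOAc–MeOH, rt; filtration, base-free work-up
Reagents that add atoms: none
Why: heterogeneous hydrogenation adds H2 syn to the tetrasubstituted enone C=C from the face opposite the existing aryl group, setting C-1 and C-2 cis to C-3 (the kinetic, contra-thermodynamic isomer), while the five benzyl ethers are cleaved by hydrogenolysis in the same pot.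

**Compound list**
1 | methyl 3,5-dihydroxybenzoate | COC(=O)c1cc(O)cc(O)c1 | starting material
2 | methyl 3,5-bis(benzyloxy)benzoate | COC(=O)c1cc(OCc2ccccc2)cc(OCc2ccccc2)c1 | intermediate
3 | 3,5-bis(benzyloxy)-N-methoxy-N-methylbenzamide | CON(C)C(=O)c1cc(OCc2ccccc2)cc(OCc2ccccc2)c1 | intermediate
4 | 4-bromophenol | Oc1ccc(Br)cc1 | starting material
5 | 1-(benzyloxy)-4-bromobenzene | Brc1ccc(OCc2ccccc2)cc1 | intermediate
6 | [4-(benzyloxy)phenyl]lithium | [Li]c1ccc(OCc2ccccc2)cc1 | intermediate (not isolated)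
7 | [4-(benzyloxy)phenyl]tributylstannane | CCCC[Sn](CCCC)(CCCC)c1ccc(OCc2ccccc2)cc1 | intermediate
8 | 1-[3,5-bis(benzyloxy)phenyl]ethan-1-one | CC(=O)c1cc(OCc2ccccc2)cc(OCc2ccccc2)c1 | starting material
9 | 1-[3,5-bis(benzyloxy)-2-bromophenyl]ethan-1-one | CC(=O)c1cc(OCc2ccccc2)cc(OCc2ccccc2)c1Br | intermediate
10 | 2-[3,5-bis(benzyloxy)-2-bromophenyl]-2-methyl-1,3-dioxolane | CC1(OCCO1)c1cc(OCc2ccccc2)cc(OCc2ccccc2)c1Br | intermediate
11 | [2,4-bis(benzyloxy)-6-(2-methyl-1,3-dioxolan-2-yl)phenyl]lithium | CC1(OCCO1)c1cc(OCc2ccccc2)cc(OCc2ccccc2)c1[Li] | intermediate (not isolated)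
12 | [2,4-bis(benzyloxy)-6-(2-methyl-1,3-dioxolan-2-yl)phenyl][3,5-bis(benzyloxy)phenyl]methanone | CC1(OCCO1)c1cc(OCc2ccccc2)cc(OCc2ccccc2)c1C(=O)c1cc(OCc2ccccc2)cc(OCc2ccccc2)c1 | intermediate (not isolated)
13 | 1-{3,5-bis(benzyloxy)-2-[3,5-bis(benzyloxy)benzoyl]phenyl}ethan-1-one | CC(=O)c1cc(OCc2ccccc2)cc(OCc2ccccc2)c1C(=O)c1cc(OCc2ccccc2)cc(OCc2ccccc2)c1 | intermediate
14 | rac-4,6-bis(benzyloxy)-3-[3,5-bis(benzyloxy)phenyl]-3-hydroxy-2,3-dihydro-1H-inden-1-one | O=C1CC(O)(c2cc(OCc3ccccc3)cc(OCc3ccccc3)c2)c2c(OCc3ccccc3)cc(OCc3ccccc3)cc12 | intermediate (not isolated)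
15 | 4,6-bis(benzyloxy)-3-[3,5-bis(benzyloxy)phenyl]-1H-inden-1-one | O=C1C=C(c2cc(OCc3ccccc3)cc(OCc3ccccc3)c2)c2c(OCc3ccccc3)cc(OCc3ccccc3)cc12 | intermediate
16 | bis({(1R)-5,7-bis(benzyloxy)-1-[3,5-bis(benzyloxy)phenyl]-1H-inden-3-yl}oxy)diphenylsilane | c1ccccc1[Si](c1ccccc1)(OC1=C[C@H](c2cc(OCc3ccccc3)cc(OCc3ccccc3)c2)c2c(OCc3ccccc3)cc(OCc3ccccc3)cc12)OC1=C[C@H](c2cc(OCc3ccccc3)cc(OCc3ccccc3)c2)c2c(OCc3ccccc3)cc(OCc3ccccc3)cc12 | intermediate (not isolated)
17 | (2R,3R)-4,6-bis(benzyloxy)-2-[4-(benzyloxy)phenyl]-3-[3,5-bis(benzyloxy)phenyl]-2,3-dihydro-1H-inden-1-one (trans) | O=C1c2cc(OCc3ccccc3)cc(OCc3ccccc3)c2[C@@H](c2cc(OCc3ccccc3)cc(OCc3ccccc3)c2)[C@@H]1c1ccc(OCc2ccccc2)cc1 | intermediate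
18 | potassium (1S)-5,7-bis(benzyloxy)-2-[4-(benzyloxy)phenyl]-1-[3,5-bis(benzyloxy)phenyl]-1H-inden-3-olate (same spatial arrangement at C-1 as in 19) | [K+].[O-]C1=C(c2ccc(OCc3ccccc3)cc2)[C@H](c2cc(OCc3ccccc3)cc(OCc3ccccc3)c2)c2c(OCc3ccccc3)cc(OCc3ccccc3)cc12 | intermediate (not isolated)
19 | (1R)-5,7-bis(benzyloxy)-2-[4-(benzyloxy)phenyl]-1-[3,5-bis(benzyloxy)phenyl]-1H-inden-3-yl trifluoromethanesulfonate | FC(F)(F)S(=O)(=O)OC1=C(c2ccc(OCc3ccccc3)cc2)[C@H](c2cc(OCc3ccccc3)cc(OCc3ccccc3)c2)c2c(OCc3ccccc3)cc(OCc3ccccc3)cc12 | intermediate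
20 | {(1S)-5,7-bis(benzyloxy)-2-[4-(benzyloxy)phenyl]-1-[3,5-bis(benzyloxy)phenyl]-1H-inden-3-yl}[4-(benzyloxy)phenyl]methanone | O=C(c1ccc(OCc2ccccc2)cc1)C1=C(c2ccc(OCc3ccccc3)cc2)[C@H](c2cc(OCc3ccccc3)cc(OCc3ccccc3)c2)c2c(OCc3ccccc3)cc(OCc3ccccc3)cc12 | intermediate
21 | [(1R,2R,3R)-3-(3,5-dihydroxyphenyl)-4,6-dihydroxy-2-(4-hydroxyphenyl)-2,3-dihydro-1H-inden-1-yl](4-hydroxyphenyl)methanone, all-cis | O=C(c1ccc(O)cc1)[C@H]1c2cc(O)cc(O)c2[C@@H](c2cc(O)cc(O)c2)[C@H]1c1ccc(O)cc1 | target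

**Step count**
Total: 12 steps.
Longest linear sequence: 8 steps (8 → 9 → 10 → 13 → 15 → 17 → 19 → 20 → 21, steps 5–12; the branch 1 → 2 → 3 → 13 → … → 21 is equally long).

**Steps most likely to fail, with fallbacks**

Step 9 (asymmetric 1,4-reduction/arylation). The hindered β-aryl indenone may reduce slowly or with low ee, and the one-pot arylation may stall. The fallback sets out from 15 and comes back at 17. Indenone 15 is reduced without stereocontrol (Stryker's reagent, PhMe2SiH, toluene) to racemic 4,6-bis(benzyloxy)-3-[3,5-bis(benzyloxy)phenyl]indan-1-one F1. A Noyori–Ikariya transfer hydrogenation (RuCl[(S,S)-TsDPEN](p-cymene), HCO2H/Et3N) is then run to about 55% conversion as a kinetic resolution. The (3S)-ketone, which takes hydride anti to its aryl group, is reduced to the cis-(1S,3S)-indanol F3. The unreacted (3R)-4,6-bis(benzyloxy)-3-[3,5-bis(benzyloxy)phenyl]indan-1-one F2 is recovered and α-arylated with 5 (Pd2(dba)3, XPhos, NaOt-Bu, toluene, 70 °C) to give 17.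

Step 11 (carbonylative Stille). CO insertion may lose to direct aryl transfer on the tetrasubstituted, hindered triflate, and the acidic indene C–H is at risk on long heating. The fallback sets out from 19 and comes back at 20. A Nozaki–Hiyama–Kishi coupling of 19 with 4-(benzyloxy)benzaldehyde (CrCl2, cat. NiCl2, DMF, rt, base-free) gives the allylic alcohol {(1S)-5,7-bis(benzyloxy)-2-[4-(benzyloxy)phenyl]-1-[3,5-bis(benzyloxy)phenyl]-1H-inden-3-yl}[4-(benzyloxy)phenyl]methanol F4 as a carbinol-epimer mixture. Dess–Martin periodinane in CH2Cl2 oxidises both epimers to 20.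

Step 12 (hydrogenation/hydrogenolysis). The tetrasubstituted alkene may reduce more slowly than the benzyl ethers cleave, and long exposure risks ketone over-reduction or double-bond migration. The fallback sets out from 20 and comes back at 21. The two events are separated: BCl3 with pentamethylbenzene (CH2Cl2, −78 °C) removes the five benzyl groups by Friedel–Crafts transfer and leaves the enone intact, giving [(1S)-1-(3,5-dihydroxyphenyl)-5,7-dihydroxy-2-(4-hydroxyphenyl)-1H-inden-3-yl](4-hydroxyphenyl)methanone F5. A short hydrogenation of F5 (H2 1 atm, Pd/C, MeOH) then only has to add H2 across the C=C from the face anti to the aryl group, giving 21.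

**Further compounds**
F1 | step 9 | rac-4,6-bis(benzyloxy)-3-[3,5-bis(benzyloxy)phenyl]-2,3-dihydro-1H-inden-1-one | O=C1CC(c2cc(OCc3ccccc3)cc(OCc3ccccc3)c2)c2c(OCc3ccccc3)cc(OCc3ccccc3)cc12
F2 | step 9 | (3R)-4,6-bis(benzyloxy)-3-[3,5-bis(benzyloxy)phenyl]-2,3-dihydro-1H-inden-1-one | O=C1C[C@H](c2cc(OCc3ccccc3)cc(OCc3ccccc3)c2)c2c(OCc3ccccc3)cc(OCc3ccccc3)cc12
F3 | step 9 | (1S,3S)-4,6-bis(benzyloxy)-3-[3,5-bis(benzyloxy)phenyl]-2,3-dihydro-1H-inden-1-ol (cis) | O[C@H]1C[C@@H](c2cc(OCc3ccccc3)cc(OCc3ccccc3)c2)c2c(OCc3ccccc3)cc(OCc3ccccc3)cc12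
F4 | step 11 | {(1S)-5,7-bis(benzyloxy)-2-[4-(benzyloxy)phenyl]-1-[3,5-bis(benzyloxy)phenyl]-1H-inden-3-yl}[4-(benzyloxy)phenyl]methanol (carbinol epimers) | OC(c1ccc(OCc2ccccc2)cc1)C1=C(c2ccc(OCc3ccccc3)cc2)[C@H](c2cc(OCc3ccccc3)cc(OCc3ccccc3)c2)c2c(OCc3ccccc3)cc(OCc3ccccc3)cc12
F5 | step 12 | [(1S)-1-(3,5-dihydroxyphenyl)-5,7-dihydroxy-2-(4-hydroxyphenyl)-1H-inden-3-yl](4-hydroxyphenyl)methanone | O=C(c1ccc(O)cc1)C1=C(c2ccc(O)cc2)[C@H](c2cc(O)cc(O)c2)c2c(O)cc(O)cc12
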